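A direct plan would build (6S,1'R)-α-turmerone (A1) in a long linear sequence from a chiral β-methyl aldehyde (enamine Michael addition to a vinyl ketone, aldol ring closure, dienyl triflate methylation, ketone synthesis). It would then epoxidise the diene to vinyl epoxide A2, open A2 with a phenolic aldehyde under Pd(0) to the cis-1,4 aryl ether A3, and finish with a boron-templated curcuminoid condensation.
- The run-up to A1 would be weak: about eight linear steps would go into a small cyclohexadiene that oxidises and aromatises easily, and its ring stereocentre would be set by a Michael addition next to an existing stereocentre.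
- The epoxidation of A1 to A2 would be weak: one reagent would have to choose one of three alkenes and one face of a conjugated diene, and the labile vinyl epoxide could not be purified.
- The Pd-catalysed opening of A2 by the phenol would be weak: the C1'–O bond and the C1' centre would be made late on the most sensitive intermediate, against 1,2-attack, β-hydride elimination and loss of water to the arene.

**Retrosynthetic overview**
1. Last, the curcuminoid is made by boron-templated aldol condensation of the aryl-ether aldehyde (C4'–OH as silyl ether) with feruloylacetone, followed by desilylation.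
2. Key disconnection: the cyclohexene ring C1'–C6', with cis oxygens at C1' (OAr) and C4' (OH) across C2'=C3', is the retron of a Diels–Alder reaction. Cutting C1'–C6' and C4'–C5' gives a (1E,3E)-1-aryloxy-4-silyloxy-3-methylbutadiene (C1'–C4', aryl ether already in place) and an (E)-nitroalkene (C5'=C6' plus the whole side chain with Cα). The nitro group at C5' is a traceless regio- and endo-director, later removed with tin hydride.
3. Cα is set beforehand by Rh/BINAP conjugate vinylation of a dienone; radical nitration turns the vinyl group into the nitrovinyl dienophile.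
4. Ring order: both arenes are bought as vanillin; the only ring formed is the cyclohexene, closed late and convergently after the aryl–O–C1' bond exists.
5. The design avoids the weak steps: there is no cyclohexadiene, no epoxide and no allylic substitution. The aryl ether comes from a Williamson reaction on prenyl bromide, and C1', C4' and C6' arise in one cycloaddition.

Key step: step 7

Assumption: the β-diketone is drawn as one keto–enol tautomer; the tautomers interconvert, so enol regiochemistry is not controlled. Ring locants follow the target's cyclohexene (C1' = OAr, C3' = CH3, C4' = OH, C6' = side chain); Cα is the side-chain CH(CH3).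

**Route**

Step 1
Reactants: 1 vanillin; 2 1-bromo-3-methylbut-2-ene (prenyl bromide)
Product: 3 3-methoxy-4-[(3-methylbut-2-en-1-yl)oxy]benzaldehyde
Conditions: K2CO3, DMF, rt
Reagents that add atoms: none
Why: Williamson ether synthesis; the phenoxide displaces the primary allylic bromide by SN2, so the future C1'–O–aryl bond is made at the start on an achiral carbon and never by substitution on the ring.

Step 2
Reactants: 3
Product: 5 (2E)-4-(4-formyl-2-methoxyphenoxy)-2-methylbut-2-enal, via 4-{[(2E)-4-hydroxy-3-methylbut-2-en-1-yl]oxy}-3-methoxybenzaldehyde 4 (not isolated)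
Conditions: SeO2 (1.5 equiv), 1,4-dioxane, 80 °C
Reagents that add atoms: selenium dioxide, O=[Se]=O
Why: Riley oxidation (ene reaction, then [2,3]-shift) attacks the (E)-methyl group of the trisubstituted alkene, and allylic alcohol 4 is oxidised on to the (E)-enal; the non-enolisable aryl aldehyde and the aryl ether are inert.

Step 3
Reactants: 5
Product: 6 4-{[(1E,3E)-4-{[tert-butyl(dimethyl)silyl]oxy}-3-methylbuta-1,3-dien-1-yl]oxy}-3-methoxybenzaldehyde
Conditions: TBSOTf (1.2 equiv), Et3N (2 equiv), Et2O, −20 → 0 °C; filtration through basic alumina, used at once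
Reagents that add atoms: tert-butyldimethylsilyl trifluoromethanesulfonate, CC(C)(C)[Si](C)(C)OS(=O)(=O)C(F)(F)F
Why: Soft enolisation to the silyl dienol ether: O-silylation of the s-trans enal puts OSi trans to C2', and γ-deprotonation puts OAr trans to C3' because an inward aryloxy group would clash with the cis α-methyl group (allylic 1,3-strain), so the (1E,3E)-diene is expected; the aryl aldehyde cannot enolise.

Step 4
Reactants: 7 (2E)-but-2-enoyl chloride; 8 (2-methylprop-1-en-1-yl)magnesium bromide
Product: 9 (2E)-6-methylhepta-2,5-dien-4-one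
Conditions: Fe(acac)3 (3 mol %), THF, −78 °C
Reagents that add atoms: none
Why: Iron-catalysed acylation of a Grignard reagent by an acid chloride (Kumada-type cross-coupling) is much faster at −78 °C than 1,2- or 1,4-addition to the product, so the cross-conjugated dienone forms in one step.

Step 5
Reactants: 9
Product: 10 (6S)-2,6-dimethylocta-2,7-dien-4-one
Conditions: [Rh(cod)2]BF4 (3 mol %), (R)-BINAP (3.3 mol %), CH2=CHBF3K (2 equiv), toluene/H2O, 100 °C (sealed)
Reagents that add atoms: potassium vinyltrifluoroborate, C=C[B-](F)(F)F.[K+]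
Why: Hayashi–Miyaura asymmetric 1,4-addition: the vinyl–Rh(I)/BINAP species inserts only the less substituted (E)-propenyl arm of the dienone (the β,β-dimethyl arm is too hindered) and the ligand sets Cα; (R)-BINAP is expected to give 6S by the model for acyclic (E)-enones, and the enantiomeric ligand is available if the sense is opposite.

Step 6
Reactants: 10
Product: 11 (6S,7E)-2,6-dimethyl-8-nitroocta-2,7-dien-4-one
Conditions: AgNO2 (3 equiv), TEMPO (0.4 equiv), 4 Å MS, 1,2-dichloroethane, 70 °C
Reagents that add atoms: silver nitrite, [Ag+].[O-]N=O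
Why: Radical nitration of a terminal alkene: NO2• adds to the CH2 terminus of the only monosubstituted alkene, TEMPO traps the secondary radical and loss of TEMPO–H gives the (E)-nitroalkene; Cα is not involved and no base is present that could deconjugate or epimerise the product.

Step 7
Reactants: 6 4-{[(1E,3E)-4-{[tert-butyl(dimethyl)silyl]oxy}-3-methylbuta-1,3-dien-1-yl]oxy}-3-methoxybenzaldehyde; 11 (6S,7E)-2,6-dimethyl-8-nitroocta-2,7-dien-4-one
Product: 12 4-{[(1S,4R,5S,6S)-4-{[tert-butyl(dimethyl)silyl]oxy}-3-methyl-6-[(2S)-6-methyl-4-oxohept-5-en-2-yl]-5-nitrocyclohex-2-en-1-yl]oxy}-3-methoxybenzaldehyde (OAr, OSi and NO2 on one face, side chain on the other)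
Conditions: 1,1'-(trans-cyclohexane-1,2-diyl)bis{3-[3,5-bis(trifluoromethyl)phenyl]thiourea} (10 mol %; the antipode that favours the face shown is chosen by screening), 6 (1.3 equiv), 4 Å MS, toluene, −30 → 0 °C
Reagents that add atoms: none
Why: Proposed new method: a normal-demand [4+2] cycloaddition in which the non-basic chiral bis-thiourea binds both nitro oxygens of 11 by double hydrogen bonding, lowers its LUMO and shields one π-face, so that the electron-rich diene 6 adds to the open face (concerted, or stepwise by vinylogous Mukaiyama–Michael addition and nitronate ring closure, with the same outcome). The closest known reaction types are the thermal Diels–Alder reaction of 1-silyloxy dienes with nitroalkenes and thiourea-catalysed enantioselective additions and cycloadditions to nitroalkenes; their combination on a 1,4-dioxygenated diene is new. The cyclohexene ring C1'–C6' is closed intermolecularly through a six-membered suprafacial transition state that forms C1'–C6' and C4'–C5' together. C1' and C4' come out cis because both oxygens occupy the outside positions of the (1E,3E)-diene, C6' comes out trans to both because the nitro group goes endo and the side chain is trans to it on the (E)-alkene, C5' is set but erased in step 8, and the absolute sense is set by the catalyst, since Cα (fixed in step 5) carries two alkyl groups of similar size and gives little bias of its own. The step needs the regiochemistry with nitro next to C4', which the silyloxy group as the strongest donor should secure over the aryloxy group (weakened by its para-formyl group) and the C3' methyl group, and it needs endo selectivity, which nitroalkenes normally show with 1-oxygenated dienes. Because Cα is already fixed, the adduct of the wrong face is a diastereomer and can be removed by chromatography.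

Step 8
Reactants: 12
Product: 13 4-({(1R,4S,6R)-4-{[tert-butyl(dimethyl)silyl]oxy}-3-methyl-6-[(2S)-6-methyl-4-oxohept-5-en-2-yl]cyclohex-2-en-1-yl}oxy)-3-methoxybenzaldehyde
Conditions: Bu3SnH (4 equiv), AIBN (0.3 equiv, in portions), toluene (0.2 M), 100 °C
Reagents that add atoms: none
Why: Radical denitration of a secondary nitroalkane with tributyltin hydride: Bu3Sn• adds to a nitro oxygen, the adduct fragments to the C5' radical and Bu3SnONO, and the radical takes hydrogen from the concentrated tin hydride before the homoallylic radical can rearrange; C5' becomes CH2 and C1', C4', C6' and Cα are untouched.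

Step 9
Reactants: 1 vanillin; 14 acetylacetone (4 equiv)
Product: 15 feruloylacetone, (1E,4Z)-5-hydroxy-1-(4-hydroxy-3-methoxyphenyl)hexa-1,4-dien-3-one (enol form)
Conditions: B2O3, B(On-Bu)3, n-BuNH2 (cat., slow addition), EtOAc, 80 °C; then 0.4 M HCl, 60 °C
Reagents that add atoms: none
Why: Pabon reaction: the boron chelate blocks the central carbon of the diketone and activates a terminal methyl group for aldol condensation with the aldehyde; excess diketone favours mono-condensation.

Step 10
Reactants: 13; 15
Product: 16 (1E,4Z,6E)-7-[4-({(1R,4S,6R)-4-{[tert-butyl(dimethyl)silyl]oxy}-3-methyl-6-[(2S)-6-methyl-4-oxohept-5-en-2-yl]cyclohex-2-en-1-yl}oxy)-3-methoxyphenyl]-5-hydroxy-1-(4-hydroxy-3-methoxyphenyl)hepta-1,4,6-trien-3-one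
Conditions: B2O3, B(On-Bu)3, n-BuNH2 (0.3 equiv, slow addition), EtOAc, 70 °C; then 5% aq AcOH, 40 °C
Reagents that add atoms: none
Why: Second Pabon condensation: only the boron-chelated diketone methyl group condenses with the aryl aldehyde, giving the (E)-alkene; the hindered side-chain enone, the silyl ether and the allylic aryl ether should survive, and mild acetic acid frees the curcuminoid without ionising the doubly allylic ring.

Step 11
Reactants: 16
Product: 17 bisabolocurcumin ether
Conditions: HF·pyridine, pyridine, THF, 0 °C → rt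
Reagents that add atoms: none
Why: Fluoride cleavage of the secondary silyl ether under buffered, weakly acidic conditions, which a curcuminoid tolerates better than base; no stereocentre is touched and the allylic C1'–O and C4'–O bonds are not ionised.

**Compound list**
1 | vanillin (4-hydroxy-3-methoxybenzaldehyde) | COc1cc(C=O)ccc1O | starting material
2 | 1-bromo-3-methylbut-2-ene (prenyl bromide) | CC(C)=CCBr | starting material
3 | 3-methoxy-4-[(3-methylbut-2-en-1-yl)oxy]benzaldehyde | COc1cc(C=O)ccc1OCC=C(C)C | intermediate
4 | 4-{[(2E)-4-hydroxy-3-methylbut-2-en-1-yl]oxy}-3-methoxybenzaldehyde | COc1cc(C=O)ccc1OC/C=C(\C)CO | intermediate (not isolated)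
5 | (2E)-4-(4-formyl-2-methoxyphenoxy)-2-methylbut-2-enal | COc1cc(C=O)ccc1OC/C=C(\C)C=O | intermediate
6 | 4-{[(1E,3E)-4-{[tert-butyl(dimethyl)silyl]oxy}-3-methylbuta-1,3-dien-1-yl]oxy}-3-methoxybenzaldehyde | COc1cc(C=O)ccc1O/C=C/C(C)=C/O[Si](C)(C)C(C)(C)C | intermediate
7 | (2E)-but-2-enoyl chloride (crotonyl chloride) | C/C=C/C(Cl)=O | starting material
8 | (2-methylprop-1-en-1-yl)magnesium bromide | CC(C)=C[Mg]Br | starting material
9 | (2E)-6-methylhepta-2,5-dien-4-one | C/C=C/C(=O)C=C(C)C | intermediate
10 | (6S)-2,6-dimethylocta-2,7-dien-4-one | C=C[C@@H](C)CC(=O)C=C(C)C | intermediate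
11 | (6S,7E)-2,6-dimethyl-8-nitroocta-2,7-dien-4-one | O=[N+]([O-])/C=C/[C@@H](C)CC(=O)C=C(C)C | intermediate
12 | 4-{[(1S,4R,5S,6S)-4-{[tert-butyl(dimethyl)silyl]oxy}-3-methyl-6-[(2S)-6-methyl-4-oxohept-5-en-2-yl]-5-nitrocyclohex-2-en-1-yl]oxy}-3-methoxybenzaldehyde | COc1cc(C=O)ccc1O[C@H]1C=C(C)[C@@H](O[Si](C)(C)C(C)(C)C)[C@@H]([N+](=O)[O-])[C@@H]1[C@@H](C)CC(=O)C=C(C)C | intermediate
13 | 4-({(1R,4S,6R)-4-{[tert-butyl(dimethyl)silyl]oxy}-3-methyl-6-[(2S)-6-methyl-4-oxohept-5-en-2-yl]cyclohex-2-en-1-yl}oxy)-3-methoxybenzaldehyde | COc1cc(C=O)ccc1O[C@H]1C=C(C)[C@@H](O[Si](C)(C)C(C)(C)C)C[C@@H]1[C@@H](C)CC(=O)C=C(C)C | intermediate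
14 | acetylacetone (pentane-2,4-dione) | CC(=O)CC(C)=O | starting material
15 | feruloylacetone (enol form) | COc1cc(/C=C/C(=O)/C=C(/C)O)ccc1O | intermediate
16 | (1E,4Z,6E)-7-[4-({(1R,4S,6R)-4-{[tert-butyl(dimethyl)silyl]oxy}-3-methyl-6-[(2S)-6-methyl-4-oxohept-5-en-2-yl]cyclohex-2-en-1-yl}oxy)-3-methoxyphenyl]-5-hydroxy-1-(4-hydroxy-3-methoxyphenyl)hepta-1,4,6-trien-3-one | COc1cc(/C=C/C(=O)/C=C(O)/C=C/c2ccc(O[C@H]3C=C(C)[C@@H](O[Si](C)(C)C(C)(C)C)C[C@@H]3[C@@H](C)CC(=O)C=C(C)C)c(OC)c2)ccc1O | intermediate
17 | bisabolocurcumin ether, (1E,4Z,6E)-5-hydroxy-1-(4-hydroxy-3-methoxyphenyl)-7-[3-methoxy-4-({(1R,4S,6R)-4-hydroxy-3-methyl-6-[(2S)-6-methyl-4-oxohept-5-en-2-yl]cyclohex-2-en-1-yl}oxy)phenyl]hepta-1,4,6-trien-3-one | COc1cc(/C=C/C(=O)/C=C(O)/C=C/c2ccc(O[C@H]3C=C(C)[C@@H](O)C[C@@H]3[C@@H](C)CC(=O)C=C(C)C)c(OC)c2)ccc1O | target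

**Step count**
Total: 11 steps. Longest linear sequence: 7 steps (1, 2, 3, 7, 8, 10, 11; the dienophile branch 4, 5, 6, 7, 8, 10, 11 is equally long).

**Steps most likely to fail**

Step 7 (Proposed new method). The hydrogen-bond catalyst may give poor face selection. Bond formation may also follow the aryloxy-directed regiochemistry, exo addition may compete, or the nitroalkene may react as a heterodiene with the silyl enol ether part of the diene. The fallback uses known chemistry, sets out from 10 and 6 and comes back at 13, so it also replaces step 8. Cross-metathesis of 10 with crotonaldehyde (second-generation Hoveyda–Grubbs catalyst, CH2Cl2, 40 °C) would give (2E,4S)-4,8-dimethyl-6-oxonona-2,7-dienal F1. Iminium catalysis with (2R,5R)-5-benzyl-2-tert-butyl-3-methylimidazolidin-4-one trifluoroacetate (or its antipode) in wet MeCN at −20 °C would make F1 the dienophile for 6. The formyl group would then be the endo- and regio-director at C5' and the amine would control the face, giving 4-{[(1R,4S,5S,6S)-4-{[tert-butyl(dimethyl)silyl]oxy}-5-formyl-3-methyl-6-[(2S)-6-methyl-4-oxohept-5-en-2-yl]cyclohex-2-en-1-yl]oxy}-3-methoxybenzaldehyde F2. Tsuji–Wilkinson decarbonylation of the aliphatic aldehyde of F2 with stoichiometric RhCl(PPh3)3 in toluene at 80–90 °C would give 13; the electron-rich aryl aldehyde should react more slowly at this temperature.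

Step 8. Fragmentation of the tin–nitro adduct may go by N–O instead of C–N cleavage (oxime formation), the reaction may stall on the unactivated secondary nitro group, or tin radicals may attack the enone or the aryl aldehyde. The fallback sets out from 12 and comes back at 13. Reduction of the nitro group with zinc dust in acetic acid would give 4-{[(1S,4R,5S,6S)-5-amino-4-{[tert-butyl(dimethyl)silyl]oxy}-3-methyl-6-[(2S)-6-methyl-4-oxohept-5-en-2-yl]cyclohex-2-en-1-yl]oxy}-3-methoxybenzaldehyde F3, handled crude. Reductive deamination through the monoalkyl diazene, with the anomeric amide N-(benzyloxy)-N-(pivaloyloxy)-4-(trifluoromethyl)benzamide in MeCN at 45 °C, would replace NH2 by H with loss of N2 and give 13 without a radical chain.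

Step 6. NO2• may add to the enone alkene or the E/Z ratio may be poor, and the product may deconjugate during isolation. The fallback sets out from 10 and comes back at 11. Lemieux–Johnson cleavage of the terminal alkene (OsO4 cat., NaIO4, 2,6-lutidine, dioxane/H2O) would give (2S)-2,6-dimethyl-4-oxohept-5-enal F4. A Henry reaction with nitromethane (cat. KF, i-PrOH, 0 °C, short contact to protect Cα) would give (6S)-7-hydroxy-2,6-dimethyl-8-nitrooct-2-en-4-one F5 as a mixture at C7. Dehydration with MsCl/Et3N at −20 °C would give 11.

**Further compounds**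
F1 | step 7 | (2E,4S)-4,8-dimethyl-6-oxonona-2,7-dienal | O=C/C=C/[C@@H](C)CC(=O)C=C(C)C
F2 | step 7 | 4-{[(1R,4S,5S,6S)-4-{[tert-butyl(dimethyl)silyl]oxy}-5-formyl-3-methyl-6-[(2S)-6-methyl-4-oxohept-5-en-2-yl]cyclohex-2-en-1-yl]oxy}-3-methoxybenzaldehyde | COc1cc(C=O)ccc1O[C@H]1C=C(C)[C@@H](O[Si](C)(C)C(C)(C)C)[C@@H](C=O)[C@@H]1[C@@H](C)CC(=O)C=C(C)C
F3 | step 8 | 4-{[(1S,4R,5S,6S)-5-amino-4-{[tert-butyl(dimethyl)silyl]oxy}-3-methyl-6-[(2S)-6-methyl-4-oxohept-5-en-2-yl]cyclohex-2-en-1-yl]oxy}-3-methoxybenzaldehyde | COc1cc(C=O)ccc1O[C@H]1C=C(C)[C@@H](O[Si](C)(C)C(C)(C)C)[C@@H](N)[C@@H]1[C@@H](C)CC(=O)C=C(C)C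
F4 | step 6 | (2S)-2,6-dimethyl-4-oxohept-5-enal | O=C[C@@H](C)CC(=O)C=C(C)C
F5 | step 6 | (6S)-7-hydroxy-2,6-dimethyl-8-nitrooct-2-en-4-one (both C7 epimers) | O=[N+]([O-])CC(O)[C@@H](C)CC(=O)C=C(C)C
A1 | direct plan | (6S)-2-methyl-6-[(1R)-4-methylcyclohexa-2,4-dien-1-yl]hept-2-en-4-one (α-turmerone) | CC1=CC[C@@H](C=C1)[C@@H](C)CC(=O)C=C(C)C
A2 | direct plan | (6S)-2-methyl-6-[(1R,4R,6S)-1-methyl-7-oxabicyclo[4.1.0]hept-2-en-4-yl]hept-2-en-4-one | C1=C[C@@]2(C)O[C@H]2C[C@@H]1[C@@H](C)CC(=O)C=C(C)C
A3 | direct plan | 4-({(1R,4S,6R)-4-hydroxy-3-methyl-6-[(2S)-6-methyl-4-oxohept-5-en-2-yl]cyclohex-2-en-1-yl}oxy)-3-methoxybenzaldehyde | COc1cc(C=O)ccc1O[C@H]1C=C(C)[C@@H](O)C[C@@H]1[C@@H](C)CC(=O)C=C(C)C
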